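## Structural features

The target is a flavone: benzene ring A is fused to the 4-pyranone ring C (a chromen-4-one), and phenyl ring B is attached to C2 by a single bond. The molecule is flat and has no stereocentre. Ring A carries 5-OH, 7-OMe and 8-OMe and leaves only C6 unsubstituted; ring C carries 3-OMe; ring B carries 2'-OMe and 5'-OH. The fragile points are the para-related 5-OH/8-oxygen pair, which makes ring A a hydroquinone derivative that oxidises easily to a 5,8-quinone, the pyranone ring, which opens in hot alkali, and the two free phenols. The real difficulty is not the skeleton but the oxygen pattern: six oxygens must be told apart, a methoxy group must sit at C8 and not at C6, and only O5 and O5' may stay unmethylated. Along the chain C2–C3–C4–C4a–C5–C6–C7–C8–C8a, oxygen sits on every second carbon (C2/O1, the C4 carbonyl, O5, O7 and C8a/O1), which is the pattern of a folded poly-β-carbonyl chain; the 3-methoxy group is an extra substituent on that chain. As long as C8 is unsubstituted, ring A is a 2-acyl-5-methoxyresorcinol with two equivalent hydroxyls beside the acyl group, so ring C can close in one way only. The hydrogen bond between 5-OH and the C4 carbonyl is then used twice: it leaves C8 as the only free para position for hydroxylation, and it lets the new 8-OH be methylated without touching 5-OH.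

## Logic of the disconnections

14 from 13: the O5'–CH2Ph bond is cut. The B-ring phenol must be masked while ring A is oxidised and methylated, and a benzyl ether resists amide bases, magnesium alkoxide, dilute acid, alkaline peroxydisulfate and alkylating agents, yet leaves under neutral conditions. The forward step must cleave the ether without reducing the C2=C3 bond or the carbonyl group.

13 from 12: the O8–CH3 bond is cut. This reduces the problem to a quinol whose two hydroxyls differ sharply in reactivity, because one is chelated to the C4 carbonyl. The forward step must alkylate once only and must keep the quinol away from air while it is an anion.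

12 from 10: the C8–O bond is cut. Removing the C8 oxygen makes ring A symmetric with respect to the acyl group, which is what allows the ring construction below, and it leaves C8 as the only position para to the free 5-OH. The forward step is a para-hydroxylation of a phenol (Elbs type), passing through 11; it must spare the benzyl ether and the pyranone in cold alkali.

10 from 7: O1–C2 and C4a–C8a are cut, passing back through 9 and 8. Both rings A and C are traced to a single open chain whose terminal six carbons are stored as a 4-methoxy-2-pyranone: the lactone is the masked ester, the ring oxygen and the lactone carbonyl become the two ortho hydroxyls, and the pyrone methoxy group becomes 7-OMe. The forward step must fold the chain in the Claisen mode and not in an aldol mode, and must then close the pyranone by cyclodehydration.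

7 from 6 and 3: the bond between the aryl ketone carbon (future C2) and the methoxy-bearing carbon (future C3) is cut. This separates ring B as a simple benzoate from a small pyrone ketone. The forward step must generate the dianion of 6 and acylate it at the terminal methoxymethyl carbon, not at the internal methylene.

6 from 4 and 5: the bond between the pyrone methylene (future C4a) and the ketone carbon (future C4) is cut. Both pieces are commercial, and the 3-methoxy group comes in with 5. The forward step must deprotonate the 6-methyl group of 4 selectively and stop after one acylation.

3 from 2 from 1: the O2–CH3 and O5–CH2Ph bonds of the B-ring ester are cut. The two hydroxyls of 1 differ because the one ortho to the ester is hydrogen-bonded, so the order benzylation first, methylation second follows from reactivity.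

## Other disconnections considered

Alternative 1: The cut runs through O1–C8a and C4–C4a, so that ring A arrives as an aryne and C2–C3–C4 with ring B as an acylketene. In the forward direction fluoride would release aryne A4 from silyl triflate A2 while dioxinone A3 cycloreverts to acylketene A5. The ketone oxygen of A5 would add to the aryne carbon remote from the neighbouring methoxy group, and the aryl anion so formed would close on the ketene carbon to give flavone A1.
- In its favour: it is convergent, forms both ring bonds under nearly neutral conditions, and has no enolate folding problem. The regiochemistry should follow from the inductive effect of the methoxy group next to the aryne bond.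
- Against it here: A1 has 5-OMe instead of 5-OH and no oxygen at C8. The endgame would need a chelation-directed demethylation, the same late para-hydroxylation and methylation as the chosen plan, and then cleavage of the sulfonate, which normally calls for base that threatens ring C. A2 and A3 each need several steps. The two reactive partners form under different conditions (fluoride at ambient temperature, thermal cycloreversion well above it). [2+2] addition to the ketene and ketene dimerisation are plausible competitors.
- Comparison: on convergence and on the mildness of the ring-forming event this alternative is the better one. On the C8 problem the two are equal, since both leave C8 unsubstituted and depend on late oxidation. On step economy after the key step (four operations against three) and on the closeness of precedent for the key step, the chosen plan is ahead.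

Alternative 2: Only O1–C8a is cut, and ring A arrives complete as a bromoarene. In the forward direction the enolate oxygen of the 2-methoxy-1,3-diketone A7 would displace the ortho bromide under copper catalysis (an intramolecular Ullmann-type O-arylation) to give flavone A6.
- In its favour: every oxygen, including 8-OMe, is in place before ring closure, so the ring A pattern is fixed by the building block and not by a late oxidation. Both phenols are masked as acetals that fall in one acid step. Only the oxygen on the B-ring side can reach C8a in a six-membered mode, so the closure is unambiguous.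
- Against it here: A7 contains a pentasubstituted benzene with bromine, two methoxy groups, an acetal-protected hydroxyl and the acyl group in a fixed order, and its preparation is long and has regiochemical problems of its own. The crossed Claisen condensation leading to A7 joins two hindered partners. Insertion of copper into an electron-rich C–Br bond with two ortho substituents is expected to be slow.
- Comparison: the one-step endgame is clearly better than the three steps of the chosen plan, and the certainty of the ring A pattern is also better. The closure itself is a known reaction type, which is equal to the chosen plan. The chosen plan wins on overall length, because ring A comes from a cheap pyrone in one operation.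

Alternative 3: C4–C4a is cut, and ring A arrives as phenol A10 bound through O1 to C2 of an acrylic acid. In the forward direction acid A9 would be activated at its carboxyl group, and the acyl carbon would attack the only free position ortho to the ether oxygen, closing ring C to give flavone A8.
- In its favour: all four methoxy groups and the C8 oxygen are present before closure. The attacked position is ortho and para to methoxy groups and is the only ortho position open, so the acylation is regiochemically fixed and electronically favoured. From A8 only a chelation-directed 5-O-demethylation and a debenzylation remain, possibly in one operation.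
- Against it here: A10 is not a commodity phenol. A9 needs a tetrasubstituted enol ether of defined E geometry, made by a C–O bond formation that is not trivial. The acidic acylation conditions endanger the benzyl ether and the electron-rich ring B. The final cleavage of one methyl ether out of five rests on chelation alone, and the 3-methoxy group also lies next to the carbonyl.
- Comparison: on the endgame (one or two operations against three) this alternative is the equal or the better of the chosen plan, and on the ring A pattern it is the better. On access to the precursor and on the number of steps before the key step the chosen plan is ahead.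

Key step: step 5

Remark: 7, 8 and 9 are written as keto forms although they should exist largely as enols or magnesium chelates. Each has one methoxy-bearing sp3 carbon between two carbonyl groups that is configurationally labile, so no configuration is assigned. In 9 the former ester carbon and the former pyrone C6 are equivalent, so calling the new ring A bond C4a–C8a is a matter of convention. LDA and Mg(OMe)2 are taken as commercial solutions.

## Route

Step 1
Reactants: 1 methyl 2,5-dihydroxybenzoate
Product: 2 methyl 5-(benzyloxy)-2-hydroxybenzoate
Conditions: BnBr (1.05 equiv), K2CO3 (1.2 equiv), acetone, reflux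
Reagents that add atoms: benzyl bromide, BrCc1ccccc1
Why: Williamson ether synthesis; the 2-OH is held in a hydrogen bond to the ester carbonyl and is the poorer nucleophile under mild carbonate conditions, so one equivalent of halide should benzylate the free 5-OH selectively.

Step 2
Reactants: 2 methyl 5-(benzyloxy)-2-hydroxybenzoate
Product: 3 methyl 5-(benzyloxy)-2-methoxybenzoate
Conditions: MeI (2 equiv), K2CO3 (2 equiv), DMF, 50 °C
Reagents that add atoms: iodomethane, CI
Why: Williamson methylation of the remaining chelated phenol, driven by the polar aprotic solvent and excess alkylating agent; no other nucleophilic site is present.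

Step 3
Reactants: 4 4-methoxy-6-methyl-2H-pyran-2-one; 5 methyl methoxyacetate
Product: 6 4-methoxy-6-(3-methoxy-2-oxopropyl)-2H-pyran-2-one
Conditions: LDA (LiN(i-Pr)2, 2.1 equiv), THF, −78 °C; then 5, −78 → −20 °C; aq HCl
Reagents that add atoms: none
Why: Crossed Claisen acylation of the extended enolate formed by deprotonation of the 6-methyl group, which is vinylogously activated by the lactone carbonyl; the second equivalent of base deprotonates the more acidic product as it forms, which should prevent a second acylation.

Step 4
Reactants: 6 4-methoxy-6-(3-methoxy-2-oxopropyl)-2H-pyran-2-one; 3 methyl 5-(benzyloxy)-2-methoxybenzoate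
Product: 7 1-[5-(benzyloxy)-2-methoxyphenyl]-2-methoxy-4-(4-methoxy-2-oxo-2H-pyran-6-yl)butane-1,3-dione
Conditions: LDA (LiN(i-Pr)2, 3.2 equiv), THF, −78 → −20 °C; then 3, −20 °C → rt; aq HCl
Reagents that add atoms: none
Why: Claisen acylation of a ketone dianion: the first deprotonation takes the methylene between pyrone and ketone, the second the methoxymethyl carbon, and the ester should react at this more basic terminal carbanion; the third equivalent of base is consumed by the more acidic diketone product.

Step 5
Reactants: 7 1-[5-(benzyloxy)-2-methoxyphenyl]-2-methoxy-4-(4-methoxy-2-oxo-2H-pyran-6-yl)butane-1,3-dione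
Product: 10 2-[5-(benzyloxy)-2-methoxyphenyl]-5-hydroxy-3,7-dimethoxy-4H-chromen-4-one, via ring-opened triketo ester 8 (not isolated), via aryl diketone 9 (not isolated)
Conditions: Mg(OMe)2 (6 equiv), MeOH, reflux, N2; then HCl/MeOH (to pH 1), 60 °C
Reagents that add atoms: none
Why: Mg(OMe)2 first converts the 1,3-diketone of 7 into its magnesium chelate, and methoxide then adds to the lactone carbonyl and opens the pyrone to the (E)-3-methoxyenoate methyl ester 8, in which the C7 oxygen stays masked as a methyl enol ether. The methylene flanked by the two ketone carbonyls of 8 (future C4a) is deprotonated within the chelate and attacks the ester carbon in a Dieckmann-type Claisen closure, a 6-(enolexo)-exo-trig process that forms C4a–C8a; loss of methoxide and enolisation aromatise ring A to the 2-acyl-5-methoxyresorcinol 9. On acidification one of the two equivalent phenolic hydroxyls adds to the aryl ketone carbon (6-exo-trig, O1–C2) and elimination of water then completes ring C, as in the last stage of a Baker–Venkataraman flavone synthesis. The closest known reactions are the magnesium alkoxide-induced Claisen cyclisation of 6-(2-oxoalkyl)-4-methoxy-2-pyrones to acylphloroglucinol monomethyl ethers and the acid cyclodehydration of o-hydroxyaryl 1,3-diketones. No stereocentre is formed, and the labile methoxy-bearing sp3 carbon of 7 becomes the sp2 carbon C3. The selectivity needed is Claisen over aldol folding: chelation holds the diketone as an enolate so that its carbonyl carbons are poor electrophiles, the aryl ketone is further shielded by the ortho-methoxy group and the branched neighbouring carbon, and the enol ether blocks the C7 carbonyl, which leaves the ester as the only good acceptor within reach of the C4a carbanion. Because 9 is symmetric about the axis through the acyl group, closure of ring C through either hydroxyl should give the same flavone 10.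

Step 6
Reactants: 10 2-[5-(benzyloxy)-2-methoxyphenyl]-5-hydroxy-3,7-dimethoxy-4H-chromen-4-one
Product: 12 2-[5-(benzyloxy)-2-methoxyphenyl]-5,8-dihydroxy-3,7-dimethoxy-4H-chromen-4-one, via potassium 8-sulfate ester 11 (not isolated)
Conditions: K2S2O8 (1.5 equiv), aq KOH, pyridine, 15 °C; then 2 M HCl, 80 °C, N2
Reagents that add atoms: potassium peroxydisulfate, [K+].[K+].[O-]S(=O)(=O)OOS(=O)(=O)[O-]
Why: Elbs persulfate oxidation: the 5-phenoxide attacks the peroxide oxygen through its para carbon C8, the only free para position, to give aryl sulfate 11, which dilute acid hydrolyses to the quinol; ring B has no free phenol, so only ring A should react, and unreacted 10 can be recovered before the hydrolysis.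

Step 7
Reactants: 12 2-[5-(benzyloxy)-2-methoxyphenyl]-5,8-dihydroxy-3,7-dimethoxy-4H-chromen-4-one
Product: 13 2-[5-(benzyloxy)-2-methoxyphenyl]-5-hydroxy-3,7,8-trimethoxy-4H-chromen-4-one
Conditions: Me2SO4 (1.05 equiv), K2CO3 (1.1 equiv), acetone, reflux, N2
Reagents that add atoms: dimethyl sulfate, COS(=O)(=O)OC
Why: Williamson methylation with one equivalent of reagent; the 5-OH is tied up in a strong hydrogen bond to the C4 carbonyl and is much less reactive, so the unchelated 8-OH should be methylated selectively.

Step 8
Reactants: 13 2-[5-(benzyloxy)-2-methoxyphenyl]-5-hydroxy-3,7,8-trimethoxy-4H-chromen-4-one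
Product: 14 5-hydroxy-2-(5-hydroxy-2-methoxyphenyl)-3,7,8-trimethoxy-4H-chromen-4-one (5,5'-dihydroxy-3,7,8,2'-tetramethoxyflavone)
Conditions: H2 (1 atm), Pd on carbon (10% Pd/C), EtOAc–MeOH, rt
Reagents that add atoms: none
Why: Catalytic hydrogenolysis of the aryl benzyl ether; the tetrasubstituted, conjugated C2=C3 bond and the carbonyl group of the flavone should not be reduced under these mild conditions.

## Compound list

1 | methyl 2,5-dihydroxybenzoate | COC(=O)c1cc(O)ccc1O | starting material
2 | methyl 5-(benzyloxy)-2-hydroxybenzoate | COC(=O)c1cc(OCc2ccccc2)ccc1O | intermediate
3 | methyl 5-(benzyloxy)-2-methoxybenzoate | COC(=O)c1cc(OCc2ccccc2)ccc1OC | intermediate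
4 | 4-methoxy-6-methyl-2H-pyran-2-one | COc1cc(C)oc(=O)c1 | starting material
5 | methyl methoxyacetate | COCC(=O)OC | starting material
6 | 4-methoxy-6-(3-methoxy-2-oxopropyl)-2H-pyran-2-one | COCC(=O)Cc1cc(OC)cc(=O)o1 | intermediate
7 | 1-[5-(benzyloxy)-2-methoxyphenyl]-2-methoxy-4-(4-methoxy-2-oxo-2H-pyran-6-yl)butane-1,3-dione (racemic, enolisable) | COc1ccc(OCc2ccccc2)cc1C(=O)C(OC)C(=O)Cc1cc(OC)cc(=O)o1 | intermediate
8 | methyl (2E)-9-[5-(benzyloxy)-2-methoxyphenyl]-3,8-dimethoxy-5,7,9-trioxonon-2-enoate (formed as its magnesium enolate, not isolated) | COC(=O)/C=C(/OC)CC(=O)CC(=O)C(OC)C(=O)c1cc(OCc2ccccc2)ccc1OC | intermediate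
9 | 1-[5-(benzyloxy)-2-methoxyphenyl]-3-(2,6-dihydroxy-4-methoxyphenyl)-2-methoxypropane-1,3-dione (not isolated) | COc1cc(O)c(C(=O)C(OC)C(=O)c2cc(OCc3ccccc3)ccc2OC)c(O)c1 | intermediate
10 | 2-[5-(benzyloxy)-2-methoxyphenyl]-5-hydroxy-3,7-dimethoxy-4H-chromen-4-one | COc1ccc(OCc2ccccc2)cc1-c1oc2cc(OC)cc(O)c2c(=O)c1OC | intermediate
11 | potassium 2-[5-(benzyloxy)-2-methoxyphenyl]-5-hydroxy-3,7-dimethoxy-4-oxo-4H-chromen-8-yl sulfate (not isolated) | COc1ccc(OCc2ccccc2)cc1-c1oc2c(OS(=O)(=O)[O-])c(OC)cc(O)c2c(=O)c1OC.[K+] | intermediate
12 | 2-[5-(benzyloxy)-2-methoxyphenyl]-5,8-dihydroxy-3,7-dimethoxy-4H-chromen-4-one | COc1ccc(OCc2ccccc2)cc1-c1oc2c(O)c(OC)cc(O)c2c(=O)c1OC | intermediate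
13 | 2-[5-(benzyloxy)-2-methoxyphenyl]-5-hydroxy-3,7,8-trimethoxy-4H-chromen-4-one | COc1ccc(OCc2ccccc2)cc1-c1oc2c(OC)c(OC)cc(O)c2c(=O)c1OC | intermediate
14 | 5-hydroxy-2-(5-hydroxy-2-methoxyphenyl)-3,7,8-trimethoxy-4H-chromen-4-one | COc1ccc(O)cc1-c1oc2c(OC)c(OC)cc(O)c2c(=O)c1OC | target

## Step count and risk

Total: 8 steps. Longest linear sequence: 7 steps (steps 1, 2, 4, 5, 6, 7, 8); the pyrone branch joins at step 4 after one step.

**Step 5 (key step).** The most likely failure is folding of the opened chain in a mode other than the Claisen one, because 8 has more acidic and more electrophilic sites than the simple one-ketone precedent. Three such processes are plausible: aldol attack of the methylene next to the enol ether on the aryl ketone, O-cyclisation of the diketone enol onto the pyrone to give a 4-pyranone, and retro-Claisen loss of the aroyl group by methoxide attack on the diketone. The fallback sets out from 6 and returns at 10, and builds ring A before ring B is attached. Treating 6 with Mg(OMe)2 in methanol is the precedented single-ketone case and should give 1-(2,6-dihydroxy-4-methoxyphenyl)-2-methoxyethan-1-one F1. Its lithium polyanion, made with excess LiN(SiMe3)2 in THF, would be acylated at carbon by ester 3 in a crossed Claisen condensation to give 9 as an isolated compound. Methanolic HCl would then close ring C to 10.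

**Step 4.** The most likely failure is incomplete or misdirected second deprotonation (metalation of the pyrone ring, or conjugate self-addition of the anions to the pyrone) together with slow acylation by an electron-rich, ortho-substituted ester, so that proton transfer from product to dianion stalls the reaction. The fallback sets out from 6 and returns at 7, and replaces the Claisen acylation by an aldol addition and an oxidation. Ester 3 would be reduced with LiAlH4 to [5-(benzyloxy)-2-methoxyphenyl]methanol F2 and oxidised with MnO2 to 5-(benzyloxy)-2-methoxybenzaldehyde F3. The dianion of 6 (two equivalents of LDA, −78 °C) should add to this much more reactive electrophile without proton-transfer problems and give 6-{4-[5-(benzyloxy)-2-methoxyphenyl]-4-hydroxy-3-methoxy-2-oxobutyl}-4-methoxy-2H-pyran-2-one F4 as a mixture of diastereomers. Dess–Martin periodinane would oxidise this β-hydroxy ketone to 7.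

**Step 6.** The most likely failure is low conversion combined with over-oxidation. Peroxydisulfate is consumed by side reactions, the quinol is oxidised further to the quinone in alkaline solution, the benzyl ether dissolves poorly in aqueous alkali, and ring C can open slowly in base. The fallback sets out from 10 and returns at 14, and introduces the C8 oxygen by halogenation and copper-mediated etherification. The chelated 5-OH would be benzylated under forcing conditions (BnBr, K2CO3, DMF, 80 °C) to 5-(benzyloxy)-2-[5-(benzyloxy)-2-methoxyphenyl]-3,7-dimethoxy-4H-chromen-4-one F5. N-Iodosuccinimide should iodinate the 5,7-dialkoxy ring at C8 to give 5-(benzyloxy)-2-[5-(benzyloxy)-2-methoxyphenyl]-8-iodo-3,7-dimethoxy-4H-chromen-4-one F6. An Ullmann-type methoxylation (NaOMe, CuBr, MeOH–DMF, 110 °C) would give 5-(benzyloxy)-2-[5-(benzyloxy)-2-methoxyphenyl]-3,7,8-trimethoxy-4H-chromen-4-one F7. Hydrogenolysis over Pd on carbon would remove both benzyl groups and give 14.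

**Step 7.** The most likely failure is loss of chemoselectivity, with the chelated hydroxyl also methylated once base and reagent are in local excess, or aerial oxidation of the quinol anion before it is alkylated. The fallback sets out from 12 and returns at 14, and replaces selective alkylation by exhaustive alkylation followed by chelation-directed dealkylation. Excess MeI and K2CO3 in DMF would give 2-[5-(benzyloxy)-2-methoxyphenyl]-3,5,7,8-tetramethoxy-4H-chromen-4-one F8. BCl3 with pentamethylbenzene in CH2Cl2 (−78 → 0 °C) should then cleave the 5-methyl ether, which is activated by chelation to the C4 carbonyl, and the benzyl ether, giving 14 directly.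

## Further compounds

F1 | step 5 | 1-(2,6-dihydroxy-4-methoxyphenyl)-2-methoxyethan-1-one | COCC(=O)c1c(O)cc(OC)cc1O
F2 | step 4 | [5-(benzyloxy)-2-methoxyphenyl]methanol | COc1ccc(OCc2ccccc2)cc1CO
F3 | step 4 | 5-(benzyloxy)-2-methoxybenzaldehyde | COc1ccc(OCc2ccccc2)cc1C=O
F4 | step 4 | 6-{4-[5-(benzyloxy)-2-methoxyphenyl]-4-hydroxy-3-methoxy-2-oxobutyl}-4-methoxy-2H-pyran-2-one (mixture of diastereomers) | COc1ccc(OCc2ccccc2)cc1C(O)C(OC)C(=O)Cc1cc(OC)cc(=O)o1
F5 | step 6 | 5-(benzyloxy)-2-[5-(benzyloxy)-2-methoxyphenyl]-3,7-dimethoxy-4H-chromen-4-one | COc1ccc(OCc2ccccc2)cc1-c1oc2cc(OC)cc(OCc3ccccc3)c2c(=O)c1OC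
F6 | step 6 | 5-(benzyloxy)-2-[5-(benzyloxy)-2-methoxyphenyl]-8-iodo-3,7-dimethoxy-4H-chromen-4-one | COc1ccc(OCc2ccccc2)cc1-c1oc2c(I)c(OC)cc(OCc3ccccc3)c2c(=O)c1OC
F7 | step 6 | 5-(benzyloxy)-2-[5-(benzyloxy)-2-methoxyphenyl]-3,7,8-trimethoxy-4H-chromen-4-one | COc1ccc(OCc2ccccc2)cc1-c1oc2c(OC)c(OC)cc(OCc3ccccc3)c2c(=O)c1OC
F8 | step 7 | 2-[5-(benzyloxy)-2-methoxyphenyl]-3,5,7,8-tetramethoxy-4H-chromen-4-one | COc1ccc(OCc2ccccc2)cc1-c1oc2c(OC)c(OC)cc(OC)c2c(=O)c1OC
A1 | alternative 1 | 3,5,7-trimethoxy-2-[2-methoxy-5-(tosyloxy)phenyl]-4H-chromen-4-one | COc1ccc(OS(=O)(=O)c2ccc(C)cc2)cc1-c1oc2cc(OC)cc(OC)c2c(=O)c1OC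
A2 | alternative 1 | 3,5-dimethoxy-2-(trimethylsilyl)phenyl trifluoromethanesulfonate | COc1cc(OC)c([Si](C)(C)C)c(OS(=O)(=O)C(F)(F)F)c1
A3 | alternative 1 | 4-methoxy-3-(5-methoxy-2,2-dimethyl-4-oxo-4H-1,3-dioxin-6-yl)phenyl 4-methylbenzenesulfonate | COc1ccc(OS(=O)(=O)c2ccc(C)cc2)cc1C1=C(OC)C(=O)OC(C)(C)O1
A4 | alternative 1 | 3,5-dimethoxybenzyne (1,2-didehydro-3,5-dimethoxybenzene) | COC1=CC(OC)=CC#C1
A5 | alternative 1 | 4-methoxy-3-(2-methoxy-3-oxoprop-2-enoyl)phenyl 4-methylbenzenesulfonate | COc1ccc(OS(=O)(=O)c2ccc(C)cc2)cc1C(=O)C(OC)=C=O
A6 | alternative 2 | 3,7,8-trimethoxy-5-(methoxymethoxy)-2-[2-methoxy-5-(methoxymethoxy)phenyl]-4H-chromen-4-one | COCOc1ccc(OC)c(c1)-c1oc2c(OC)c(OC)cc(OCOC)c2c(=O)c1OC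
A7 | alternative 2 | 1-[2-bromo-3,4-dimethoxy-6-(methoxymethoxy)phenyl]-2-methoxy-3-[2-methoxy-5-(methoxymethoxy)phenyl]propane-1,3-dione | COCOc1ccc(OC)c(c1)C(=O)C(OC)C(=O)c1c(Br)c(OC)c(OC)cc1OCOC
A8 | alternative 3 | 2-[5-(benzyloxy)-2-methoxyphenyl]-3,5,7,8-tetramethoxy-4H-chromen-4-one | COc1ccc(OCc2ccccc2)cc1-c1oc2c(OC)c(OC)cc(OC)c2c(=O)c1OC
A9 | alternative 3 | (2E)-3-[5-(benzyloxy)-2-methoxyphenyl]-2-methoxy-3-(2,3,5-trimethoxyphenoxy)prop-2-enoic acid | OC(=O)/C(OC)=C(\Oc1cc(OC)cc(OC)c1OC)c1cc(OCc2ccccc2)ccc1OC
A10 | alternative 3 | 2,3,5-trimethoxyphenol | COc1cc(O)c(OC)c(OC)c1
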